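## Analysis of the target

Compound 30 is the 7-O-ether of 7-hydroxycoumarin with a primary allylic alcohol whose (E)-3-methylpent-2-enyl chain ends at C8 of a 1,5-dimethyl-6-oxabicyclo[3.2.1]octan-2-ol. The bicycle is a cyclohexane (C1, C2, C3, C4, C5, C8) and an oxolane (C1, C7, O6, C5, C8) that share C1, C8 and C5. It has four stereocentres, 1R, 2R, 5S and 8R: the bridgeheads C1 and C5 are quaternary and each carries a methyl group, the O6–C7 bridge is diaxial on the cyclohexane chair, the C8 chain is equatorial on that chair and lies on the side of the O6–C7 bridge, and the C2 hydroxyl is equatorial. C1, C8 and C5 are contiguous, so two quaternary centres flank a tertiary one; their relative and absolute configuration is the main difficulty. Sensitive functions are the coumarin lactone (hydride, hydroxide, strong nucleophiles), the allylic aryl ether (acid, SN2′ displacement) and the trisubstituted (E)-alkene, which rules out unselective hydrogenation, strong electrophiles and hot acid. The strategy rests on the C3–C4 bond, which lies in the three-carbon bridge between the oxygen-bearing carbons C2 and C5: with C2 as a ketone and C3=C4 as an alkene it is the product of an aldol condensation. If C7 is also raised to a lactone carbonyl, the aldol partners are an acetyl group on C1 and a formyl group on C5 of a γ-butyrolactone (C7, O6, C5, C8, C1), a small ring on which C5, C8 and C1 can be set one after another.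

## Retrosynthetic reasoning

The last bond to be made is the ether bond between the allylic CH2 of the chain and the phenolic oxygen of 29: 30 ⇒ 28 + 29. The coumarin lactone would not survive the hydride, amide-base and copper-hydride steps that the core needs, and a primary allylic alcohol and an acidic phenol are joined cleanly under Mitsunobu conditions. Diol 28 comes from silyl ether 27.

In 27 the C7 methylene is traced back to a lactone carbonyl (27 ⇐ 26 ⇐ 25), the C2 carbinol to a ketone (25 ⇐ 24) and the C3–C4 single bond to an enone (24 ⇐ 23). No skeletal bond is cut here. The purpose is to reach 23, in which C2=O and C3=C4 form the aldol retron and the C7 carbonyl ties C1 and O6 into a five-membered ring. Forward, hydride has to be added to C4, then to C2 from the face away from the lactone bridge, and the C7 carbonyl oxygen has to be removed.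

The C3=C4 bond of 23 is cut: 23 ⇐ 22 ⇐ 21. This is the one C–C bond of the carbocycle whose disconnection leaves a monocyclic precursor with all three stereocentres on one small ring, and it uses the only enolisable position of 21. Cutting C1–C2 or C4–C5 instead would break a bond to a quaternary centre and give up the lactone as stereochemical template. The gain is that the bridged carbocycle forms in a step that creates no stereocentre. Forward, the acetyl methyl group must be enolised, added to the formyl group and the aldol dehydrated without opening the β-keto lactone.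

The formyl group of 21 is taken back to the hydroxymethyl group of 20 and its 4-methoxybenzyl ether 19, and the acetyl group is removed from C1: 19 ⇐ 18 + 17, the enolate 18 coming from lactone 16. Acylating the enolate creates the quaternary centre under the control of the neighbouring C8 chain: the acyl group enters anti to it and therefore cis to the C5 substituent that becomes the aldehyde. Introducing the methyl group last would give the wrong C1 epimer.

Lactone 16 is opened at O6–C7 and C7 is reduced to the terminal carbon of an isopropenyl group: 16 ⇐ 15 ⇐ 14 ⇐ 13 ⇐ 12. The C1–C8 bond is then cut, 12 ⇐ 10 + 11. An ester enolate would give 16 in one step, but such enolates do not open trisubstituted epoxides at a useful rate, whereas copper-catalysed Grignard reagents do. Two extra redox steps are the price of a reliable C–C bond formation. Forward, the oxirane CH carbon of 10 must be attacked with inversion; this is the only SN2 path, because the other oxirane carbon is fully substituted.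

Epoxide 10 is the ether of epoxy alcohol 9, whose oxirane C–O bonds are cut back to the (Z)-allylic alcohol 8. An asymmetric epoxidation of an allylic alcohol sets C5 and C8 in one step under reagent control, and the alkene geometry becomes relative configuration. With the (Z)-alkene the hydroxymethyl group and the chain are cis on the oxirane and, after inversion at C8, trans on the lactone, as the aldol step requires. The (E)-isomer, though easier to make, would lead to the useless diastereomer.

Alcohol 8 comes from ester 7, whose C2=C3 bond is cut by a (Z)-selective phosphonate olefination: 7 ⇐ 5 + 6. Aldehyde 5 is the trisnor aldehyde of silyl ether 2 (5 ⇐ 4 ⇐ 3 ⇐ 2 ⇐ 1). The whole chain with its (E)-alkene and terminal oxygen therefore comes from 1 and never has to be built. Forward, the terminal isopropylidene group of 2 must be degraded without touching the C2=C3 alkene.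

## Alternatives that were turned down

Alternative 1: The O6–C7 bond is cut and C7 is traced back to one of two methyl groups on C1. The precursor is the tertiary cyclohexanol A2 with a gem-dimethyl group, and the product is the bicyclic ether A1, whose chain is only a 2-cyanoethyl stub. Forward, PhI(OAc)2 and I2 under irradiation turn the C5 hydroxyl into a hypoiodite, the alkoxyl radical takes a hydrogen atom from the methyl group that is 1,3-diaxial to it, and the oxygen displaces the resulting iodide.
- For: the oxolane forms directly at the ether oxidation level, C2 already carries its oxygen, and C1 is set by proximity, since only the methyl group cis to the C5 oxygen can be reached.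
- Against: a tertiary alkoxyl radical flanked by C4, C8 and a methyl group fragments easily by β-scission, and the hydrogen transfer needs the chair in which the C5 oxygen and a C1 methyl group are both axial. The reagent pair also attacks alkenes, so the chain must be truncated and the (E)-trisubstituted alkene built later from the nitrile by olefination of a methyl ketone, with no reliable control of geometry. The three stereocentres of A2 need their own enantioselective synthesis.
- Comparison: Alternative 1 is stronger in redox economy, since it needs no lactone-to-ether reduction. The chosen route offers instead the complete (E)-chain from 1 and a key step with one reactive site and no competing fragmentation.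

Alternative 2: Two bonds are cut at once, C1–C8 and O6–C7, leading from the bicyclic keto lactone A3 to the acyclic β-keto ester A4. A4 would be made from (S)-linalool A5 and carries a silyl ether on the C5 oxygen and a vinyl sulfone whose β-carbon is C8. Forward, Bu4NF removes the silyl group and generates the β-keto ester enolate; C1 adds to C8 in a 6-exo-trig Michael reaction and the C5 alkoxide acylates on the cis ester to close the lactone.
- For: both rings and the saturated C2 ketone arise in one operation, C5 comes from the chiral pool, and the sulfone is a handle for attaching the chain.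
- Against: C1 and C8 are both created in this step under the sole influence of C5. Lactonisation can select the C1 epimer only if the Michael addition is reversible, and it does nothing for C8, whose configuration depends on a transition state that must tell a methyl group from an oxygen substituent on C5. The chain must then be attached by alkylating the sulfonyl carbanion next to the congested C8 in the presence of an enolisable ketone, and the sulfone removed reductively.
- Comparison: on ring-forming efficiency Alternative 2 is clearly stronger. The chosen route offers a C8 centre fixed by an SN2 inversion, a C1 centre fixed by a kinetically controlled acylation, and the finished side chain.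

Alternative 3: The C4–C5 bond is cut, from the bicyclic ketone A6 (chain shortened to a 2-pivaloyloxyethyl group) to the oxolane A7, which has a hydrogen on C5 and a vinyl ketone on C1. Forward, photoexcited (Bu4N)4W10O32 abstracts the C5 hydrogen, the α-oxy radical adds to the terminal alkene carbon in a 6-endo closure, and the reduced tungstate reduces the resulting α-keto radical.
- For: the quaternary centre C5 and the carbocycle come from a C–H bond with no prior functionalisation. The configuration at C5 of A7 is irrelevant, because the radical is planar and the bridge can only close cis. The ether and the saturated ketone are already at their final oxidation levels.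
- Against: hydrogen abstraction is not confined to C5. The two C7 hydrogens are also α to oxygen and far less hindered, and the allylic C–H bonds of the real side chain would compete, which again forces a truncated chain and a later olefination of uncertain geometry. The vinyl ketone is prone to polymerisation and to intermolecular radical addition, and C1 and C8 of A7 still need an asymmetric synthesis.
- Comparison: Alternative 3 is the most economical in oxidation-state changes. The chosen route offers a polar bond formation whose site selectivity is dictated by the substrate (one enolisable carbon, one aldehyde) and the intact chain.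

Key step: step 14

Remark: the chain oxygen is carried as a tert-butyldiphenylsilyl (TBDPS) ether from step 1 on, because an acetate would not survive steps 5, 8, 11 and 17; the starting terpene is therefore the free alcohol 1.

## Route

Step 1
Reactants: 1 geraniol, (2E)-3,7-dimethylocta-2,6-dien-1-ol
Product: 2 tert-butyl{[(2E)-3,7-dimethylocta-2,6-dien-1-yl]oxy}diphenylsilane
Conditions: t-BuPh2SiCl, imidazole, CH2Cl2, 0 °C → rt
Reagents that add atoms: tert-butyl(chloro)diphenylsilane, CC(C)(C)[Si](Cl)(c1ccccc1)c1ccccc1
Why: Silylation of a primary alcohol with imidazole as base and nucleophilic catalyst. The TBDPS ether is chosen because it has to survive hydride, amide base, organocopper and Lewis acid and is removed last by fluoride.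

Step 2
Reactants: 2 tert-butyl{[(2E)-3,7-dimethylocta-2,6-dien-1-yl]oxy}diphenylsilane
Product: 3 tert-butyl{[(2E)-5-(3,3-dimethyloxiran-2-yl)-3-methylpent-2-en-1-yl]oxy}diphenylsilane (racemic at the oxirane CH)
Conditions: mCPBA (1.0 equiv), NaHCO3, CH2Cl2, −20 → 0 °C
Reagents that add atoms: 3-chloroperoxybenzoic acid, O=C(OO)c1cccc(Cl)c1
Why: Peracid (Prilezhaev) epoxidation is electrophilic and should take the more electron-rich, less shielded C6=C7 alkene; the C2=C3 alkene is deactivated by the allylic oxygen and screened by the silyl group. The new stereocentre is racemic and is destroyed in step 3.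

Step 3
Reactants: 3 tert-butyl{[(2E)-5-(3,3-dimethyloxiran-2-yl)-3-methylpent-2-en-1-yl]oxy}diphenylsilane
Product: 5 (4E)-6-[(tert-butyldiphenylsilyl)oxy]-4-methylhex-4-enal, via vicinal diol 4 (not isolated)
Conditions: H5IO6, THF/H2O, 0 °C → rt
Reagents that add atoms: water, O (taken up in diol 4; this oxygen leaves again with the acetone)
Why: Aqueous periodic acid opens the epoxide to the glycol and cleaves it (Malaprade reaction) to the aldehyde and acetone. The silyl ether and the trisubstituted alkene are inert to periodate.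

Step 4
Reactants: 5 (4E)-6-[(tert-butyldiphenylsilyl)oxy]-4-methylhex-4-enal; 6 ethyl 2-[bis(2,2,2-trifluoroethoxy)phosphoryl]propanoate
Product: 7 ethyl (2Z,6E)-8-[(tert-butyldiphenylsilyl)oxy]-2,6-dimethylocta-2,6-dienoate
Conditions: KN(SiMe3)2, 18-crown-6, THF, −78 °C
Reagents that add atoms: none
Why: Still–Gennari variant of the Horner–Wadsworth–Emmons olefination: with the trifluoroethyl phosphonate and a dissociated potassium counter-ion the first-formed adduct eliminates faster than it equilibrates, which should give the (Z)-trisubstituted enoate.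

Step 5
Reactants: 7 ethyl (2Z,6E)-8-[(tert-butyldiphenylsilyl)oxy]-2,6-dimethylocta-2,6-dienoate
Product: 8 (2Z,6E)-8-[(tert-butyldiphenylsilyl)oxy]-2,6-dimethylocta-2,6-dien-1-ol
Conditions: i-Bu2AlH (2.2 equiv), CH2Cl2, −78 → −40 °C
Reagents that add atoms: none
Why: 1,2-Reduction of the conjugated ester by the aluminium hydride gives the allylic alcohol without touching the alkene geometry or the silyl ether.

Step 6
Reactants: 8 (2Z,6E)-8-[(tert-butyldiphenylsilyl)oxy]-2,6-dimethylocta-2,6-dien-1-ol
Product: 9 [(2S,3R)-3-{(3E)-5-[(tert-butyldiphenylsilyl)oxy]-3-methylpent-3-en-1-yl}-2-methyloxiran-2-yl]methanol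
Conditions: Ti(OiPr)4 (cat.), L-(+)-diethyl tartrate (cat.), t-BuOOH, 4 Å MS, CH2Cl2, −20 °C
Reagents that add atoms: tert-butyl hydroperoxide, CC(C)(C)OO
Why: Sharpless asymmetric epoxidation of the only free allylic alcohol. With L-(+)-diethyl tartrate the oxygen is delivered to the face that gives the (2S,3R)-epoxide, which fixes C5 in its final configuration and C8 in the configuration that step 8 inverts. The (Z)-alkene places the hydroxymethyl group and the chain cis on the oxirane.

Step 7
Reactants: 9 [(2S,3R)-3-{(3E)-5-[(tert-butyldiphenylsilyl)oxy]-3-methylpent-3-en-1-yl}-2-methyloxiran-2-yl]methanol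
Product: 10 tert-butyl{[(2E)-5-[(2R,3S)-3-{[(4-methoxybenzyl)oxy]methyl}-3-methyloxiran-2-yl]-3-methylpent-2-en-1-yl]oxy}diphenylsilane
Conditions: NaH, 4-MeOC6H4CH2Cl, Bu4NI (cat.), THF/DMF, 0 °C
Reagents that add atoms: 4-methoxybenzyl chloride, COc1ccc(CCl)cc1
Why: Williamson etherification of the sodium alkoxide; in an aprotic medium at 0 °C benzylation should outrun Payne rearrangement. The 4-methoxybenzyl (PMB) ether is inert to the organometallic, borane and amide-base steps and is later removed oxidatively at neutral pH.

Step 8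
Reactants: 10 tert-butyl{[(2E)-5-[(2R,3S)-3-{[(4-methoxybenzyl)oxy]methyl}-3-methyloxiran-2-yl]-3-methylpent-2-en-1-yl]oxy}diphenylsilane; 11 isopropenylmagnesium bromide, CH2=C(CH3)MgBr
Product: 12 (2R,3R,6E)-8-[(tert-butyldiphenylsilyl)oxy]-1-[(4-methoxybenzyl)oxy]-2,6-dimethyl-3-(prop-1-en-2-yl)oct-6-en-2-ol
Conditions: CuI (10 mol %), THF, −30 → 0 °C; then aqueous quench
Reagents that add atoms: none
Why: Copper-catalysed SN2 opening of a trisubstituted epoxide by an sp2 Grignard reagent: the oxirane carbon bearing the methyl group is fully substituted, so backside attack can occur only at the CH carbon (C8), with inversion, giving the (3R) centre and the free tertiary alcohol at C5. Ester enolates are too weakly nucleophilic for this hindered epoxide, which is why the C1–C7 unit enters as an isopropenyl group.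

Step 9
Reactants: 12 (2R,3R,6E)-8-[(tert-butyldiphenylsilyl)oxy]-1-[(4-methoxybenzyl)oxy]-2,6-dimethyl-3-(prop-1-en-2-yl)oct-6-en-2-ol
Product: 14 (2R,3R,6E)-8-[(tert-butyldiphenylsilyl)oxy]-3-(1-hydroxypropan-2-yl)-1-[(4-methoxybenzyl)oxy]-2,6-dimethyloct-6-en-2-ol (both epimers at the new CH(CH3) carbon), via alkylborane 13 (not isolated)
Conditions: 9-BBN (2.5 equiv), THF, 0 °C → rt; then NaOH, H2O2, 0 °C → rt
Reagents that add atoms: 9-borabicyclo[3.3.1]nonane, B1C2CCCC1CCC2 (its boron is lost again when 13 is oxidised); hydrogen peroxide, OO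
Why: Hydroboration–oxidation: 9-BBN adds to the 1,1-disubstituted alkene far faster than to the trisubstituted one and places boron on the terminal carbon, so oxidation gives the primary alcohol that becomes C7. The new CH(CH3) centre (C1) forms without control, which is harmless because step 11 enolises it.

Step 10
Reactants: 14 (2R,3R,6E)-8-[(tert-butyldiphenylsilyl)oxy]-3-(1-hydroxypropan-2-yl)-1-[(4-methoxybenzyl)oxy]-2,6-dimethyloct-6-en-2-ol
Product: 16 (4R,5R)-4-{(3E)-5-[(tert-butyldiphenylsilyl)oxy]-3-methylpent-3-en-1-yl}-5-{[(4-methoxybenzyl)oxy]methyl}-3,5-dimethyloxolan-2-one (both C3 epimers), via lactol 15 (not isolated)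
Conditions: TEMPO (20 mol %), PhI(OAc)2 (2.5 equiv), CH2Cl2, rt
Reagents that add atoms: none
Why: Nitroxyl-catalysed oxidation (oxoammonium ion from TEMPO) takes the primary alcohol to the aldehyde, which the tertiary hydroxyl traps as the lactol; a second oxidation gives the γ-lactone. The tertiary alcohol, the PMB ether and the alkene are not oxidised.

Step 11
Reactants: 16 (4R,5R)-4-{(3E)-5-[(tert-butyldiphenylsilyl)oxy]-3-methylpent-3-en-1-yl}-5-{[(4-methoxybenzyl)oxy]methyl}-3,5-dimethyloxolan-2-one; 17 acetyl chloride
Product: 19 (3S,4R,5R)-3-acetyl-4-{(3E)-5-[(tert-butyldiphenylsilyl)oxy]-3-methylpent-3-en-1-yl}-5-{[(4-methoxybenzyl)oxy]methyl}-3,5-dimethyloxolan-2-one, via lithium enolate 18 (not isolated)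
Conditions: LiN(i-Pr)2, THF, −78 °C; enolate solution added to 17 (excess), THF, −78 °C
Reagents that add atoms: none
Why: Kinetic deprotonation gives the lactone enolate, in which both C1 epimers converge, and C-acylation by the acid chloride (inverse addition to suppress O-acylation) creates the quaternary C1. The acyl group should enter on the enolate face anti to the adjacent C8 chain, which places the acetyl group cis to the CH2OPMB group on C5 and gives the (3S) centre.

Step 12
Reactants: 19 (3S,4R,5R)-3-acetyl-4-{(3E)-5-[(tert-butyldiphenylsilyl)oxy]-3-methylpent-3-en-1-yl}-5-{[(4-methoxybenzyl)oxy]methyl}-3,5-dimethyloxolan-2-one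
Product: 20 (3S,4R,5R)-3-acetyl-4-{(3E)-5-[(tert-butyldiphenylsilyl)oxy]-3-methylpent-3-en-1-yl}-5-(hydroxymethyl)-3,5-dimethyloxolan-2-one
Conditions: DDQ, CH2Cl2/pH 7 buffer, 0 °C → rt
Reagents that add atoms: none
Why: Oxidative cleavage of the electron-rich benzyl ether by DDQ (hydride abstraction, then hydrolysis of the oxocarbenium ion) runs at neutral pH. This matters because an alkoxide at this oxygen could add to the cis acetyl group and cleave the β-keto lactone by retro-Claisen acyl transfer, so 20 is best carried on at once. The TBDPS ether is not affected.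

Step 13
Reactants: 20 (3S,4R,5R)-3-acetyl-4-{(3E)-5-[(tert-butyldiphenylsilyl)oxy]-3-methylpent-3-en-1-yl}-5-(hydroxymethyl)-3,5-dimethyloxolan-2-one
Product: 21 (2R,3R,4S)-4-acetyl-3-{(3E)-5-[(tert-butyldiphenylsilyl)oxy]-3-methylpent-3-en-1-yl}-2,4-dimethyl-5-oxooxolane-2-carbaldehyde
Conditions: Dess–Martin periodinane, NaHCO3, CH2Cl2, 0 °C → rt
Reagents that add atoms: none
Why: Dess–Martin oxidation of the neopentylic primary alcohol under buffered, non-basic conditions. The aldehyde carbon is attached to a quaternary carbon, so it can neither enolise nor epimerise.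

Step 14
Reactants: 21 (2R,3R,4S)-4-acetyl-3-{(3E)-5-[(tert-butyldiphenylsilyl)oxy]-3-methylpent-3-en-1-yl}-2,4-dimethyl-5-oxooxolane-2-carbaldehyde
Product: 23 (1S,5S,8R)-8-{(3E)-5-[(tert-butyldiphenylsilyl)oxy]-3-methylpent-3-en-1-yl}-1,5-dimethyl-6-oxabicyclo[3.2.1]oct-3-ene-2,7-dione, via aldol 22 (not isolated)
Conditions: DBU (2 equiv), toluene, rt → 60 °C
Reagents that add atoms: none
Why: DBU deprotonates the acetyl methyl group, the only enolisable position of 21 (C1 and C5 are quaternary and the aldehyde has no α-hydrogen), and the enolate carbon C3 adds to the formyl carbon C4 to give aldol 22. The closest known reaction type is the base-mediated intramolecular aldol condensation of a methyl ketone with a tethered non-enolisable aldehyde to a cyclohex-2-enone. The six-membered ring C1–C2–C3–C4–C5–C8 closes in the 6-(enolendo)-exo-trig mode, since both enolate carbons lie in the new ring. E1cB loss of water from 22 then forms C3=C4, which is conjugated with the C2 ketone and lies away from both bridgeheads, so no bridgehead alkene arises. No stereocentre is created; the carbinol centre of 22 is transient. The closure needs the acetyl and formyl groups cis on the lactone, which holds because both were placed anti to the C8 chain in steps 6, 8 and 11. It also needs a base that does not add to the β-keto lactone, which a nucleophile would cleave by retro-Claisen attack at C2 or C7; the amidine is non-nucleophilic, and the irreversible dehydration drains the reversible aldol equilibrium.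

Step 15
Reactants: 23 (1S,5S,8R)-8-{(3E)-5-[(tert-butyldiphenylsilyl)oxy]-3-methylpent-3-en-1-yl}-1,5-dimethyl-6-oxabicyclo[3.2.1]oct-3-ene-2,7-dione
Product: 24 (1S,5S,8R)-8-{(3E)-5-[(tert-butyldiphenylsilyl)oxy]-3-methylpent-3-en-1-yl}-1,5-dimethyl-6-oxabicyclo[3.2.1]octane-2,7-dione
Conditions: [(Ph3P)CuH]6, toluene, H2O (5 equiv), rt
Reagents that add atoms: none
Why: Conjugate reduction by the phosphine-stabilised copper hydride: hydride is transferred to the β-carbon C4 and water protonates the copper enolate. Isolated alkenes, the lactone and the saturated ketone formed are not reduced by this reagent.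

Step 16
Reactants: 24 (1S,5S,8R)-8-{(3E)-5-[(tert-butyldiphenylsilyl)oxy]-3-methylpent-3-en-1-yl}-1,5-dimethyl-6-oxabicyclo[3.2.1]octane-2,7-dione
Product: 25 (1S,2R,5S,8R)-8-{(3E)-5-[(tert-butyldiphenylsilyl)oxy]-3-methylpent-3-en-1-yl}-2-hydroxy-1,5-dimethyl-6-oxabicyclo[3.2.1]octan-7-one
Conditions: NaBH4, CeCl3·7H2O, MeOH, −40 → −20 °C
Reagents that add atoms: none
Why: Hydride addition to the C2 ketone (Luche conditions) should occur on the face syn to C8, that is axially on the chair and anti to the C1–C7 bond, because the other face is covered by the lactone bridge; this gives the equatorial (2R) alcohol, which is also the more stable epimer. Borohydride does not reduce the lactone at this temperature, and the cerium salt keeps the medium from becoming basic enough for retro-Claisen cleavage.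

Step 17
Reactants: 25 (1S,2R,5S,8R)-8-{(3E)-5-[(tert-butyldiphenylsilyl)oxy]-3-methylpent-3-en-1-yl}-2-hydroxy-1,5-dimethyl-6-oxabicyclo[3.2.1]octan-7-one
Product: 26 (1S,2R,5S,8R)-8-{(3E)-5-[(tert-butyldiphenylsilyl)oxy]-3-methylpent-3-en-1-yl}-1,5-dimethyl-6-oxabicyclo[3.2.1]octane-2,7-diol (both C7 epimers)
Conditions: i-Bu2AlH (2.5 equiv), CH2Cl2, −78 °C
Reagents that add atoms: none
Why: Partial reduction of the γ-lactone by the aluminium hydride at −78 °C stops at the aluminium hemiacetal, which gives the lactol on work-up. One extra equivalent is consumed by the C2 hydroxyl.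

Step 18
Reactants: 26 (1S,2R,5S,8R)-8-{(3E)-5-[(tert-butyldiphenylsilyl)oxy]-3-methylpent-3-en-1-yl}-1,5-dimethyl-6-oxabicyclo[3.2.1]octane-2,7-diol
Product: 27 (1R,2R,5S,8R)-8-{(3E)-5-[(tert-butyldiphenylsilyl)oxy]-3-methylpent-3-en-1-yl}-1,5-dimethyl-6-oxabicyclo[3.2.1]octan-2-ol
Conditions: Et3SiH, BF3·OEt2, CH2Cl2, −78 → −40 °C
Reagents that add atoms: none
Why: Ionic hydrogenation: the Lewis acid ionises the lactol to the cyclic oxocarbenium ion (C7=O6, neither atom a bridgehead), which the silane reduces to the C7 methylene group. No stereocentre is involved.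

Step 19
Reactants: 27 (1R,2R,5S,8R)-8-{(3E)-5-[(tert-butyldiphenylsilyl)oxy]-3-methylpent-3-en-1-yl}-1,5-dimethyl-6-oxabicyclo[3.2.1]octan-2-ol
Product: 28 (1R,2R,5S,8R)-8-[(3E)-5-hydroxy-3-methylpent-3-en-1-yl]-1,5-dimethyl-6-oxabicyclo[3.2.1]octan-2-ol
Conditions: Bu4NF, THF, 0 °C → rt
Reagents that add atoms: none
Why: Fluoride cleaves the Si–O bond of the primary allylic silyl ether; nothing else in 27 reacts with this reagent.

Step 20
Reactants: 28 (1R,2R,5S,8R)-8-[(3E)-5-hydroxy-3-methylpent-3-en-1-yl]-1,5-dimethyl-6-oxabicyclo[3.2.1]octan-2-ol; 29 7-hydroxycoumarin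
Product: 30 7-{[(2E)-5-[(1R,2R,5S,8R)-2-hydroxy-1,5-dimethyl-6-oxabicyclo[3.2.1]octan-8-yl]-3-methylpent-2-en-1-yl]oxy}-2H-chromen-2-one
Conditions: PPh3, DIAD, THF, 0 °C → rt
Reagents that add atoms: none
Why: Mitsunobu etherification: the acidic phenol protonates the betaine and its anion displaces the alkoxyphosphonium group at the primary allylic carbon by SN2, which keeps the (E)-geometry. The hindered secondary hydroxyl at C2, next to a quaternary carbon, should not be activated at a comparable rate.

## Compound list

1 | geraniol, (2E)-3,7-dimethylocta-2,6-dien-1-ol | CC(C)=CCC/C(C)=C/CO | starting material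
2 | tert-butyl{[(2E)-3,7-dimethylocta-2,6-dien-1-yl]oxy}diphenylsilane | CC(C)=CCC/C(C)=C/CO[Si](c1ccccc1)(c1ccccc1)C(C)(C)C | intermediate
3 | tert-butyl{[(2E)-5-(3,3-dimethyloxiran-2-yl)-3-methylpent-2-en-1-yl]oxy}diphenylsilane (racemic) | CC1(C)OC1CC/C(C)=C/CO[Si](c1ccccc1)(c1ccccc1)C(C)(C)C | intermediate
4 | (6E)-8-[(tert-butyldiphenylsilyl)oxy]-2,6-dimethyloct-6-ene-2,3-diol (racemic, not isolated) | CC(C)(O)C(O)CC/C(C)=C/CO[Si](c1ccccc1)(c1ccccc1)C(C)(C)C | intermediate
5 | (4E)-6-[(tert-butyldiphenylsilyl)oxy]-4-methylhex-4-enal | O=CCC/C(C)=C/CO[Si](c1ccccc1)(c1ccccc1)C(C)(C)C | intermediate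
6 | ethyl 2-[bis(2,2,2-trifluoroethoxy)phosphoryl]propanoate | CCOC(=O)C(C)P(=O)(OCC(F)(F)F)OCC(F)(F)F | starting material
7 | ethyl (2Z,6E)-8-[(tert-butyldiphenylsilyl)oxy]-2,6-dimethylocta-2,6-dienoate | CCOC(=O)/C(C)=C\CC/C(C)=C/CO[Si](c1ccccc1)(c1ccccc1)C(C)(C)C | intermediate
8 | (2Z,6E)-8-[(tert-butyldiphenylsilyl)oxy]-2,6-dimethylocta-2,6-dien-1-ol | OC/C(C)=C\CC/C(C)=C/CO[Si](c1ccccc1)(c1ccccc1)C(C)(C)C | intermediate
9 | [(2S,3R)-3-{(3E)-5-[(tert-butyldiphenylsilyl)oxy]-3-methylpent-3-en-1-yl}-2-methyloxiran-2-yl]methanol | C/C(=C\CO[Si](c1ccccc1)(c1ccccc1)C(C)(C)C)CC[C@H]1O[C@@]1(C)CO | intermediate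
10 | tert-butyl{[(2E)-5-[(2R,3S)-3-{[(4-methoxybenzyl)oxy]methyl}-3-methyloxiran-2-yl]-3-methylpent-2-en-1-yl]oxy}diphenylsilane | C/C(=C\CO[Si](c1ccccc1)(c1ccccc1)C(C)(C)C)CC[C@H]1O[C@@]1(C)COCc1ccc(OC)cc1 | intermediate
11 | isopropenylmagnesium bromide (prop-1-en-2-ylmagnesium bromide) | C=C(C)[Mg]Br | starting material
12 | (2R,3R,6E)-8-[(tert-butyldiphenylsilyl)oxy]-1-[(4-methoxybenzyl)oxy]-2,6-dimethyl-3-(prop-1-en-2-yl)oct-6-en-2-ol | C/C(=C\CO[Si](c1ccccc1)(c1ccccc1)C(C)(C)C)CC[C@@H]([C@@](C)(O)COCc1ccc(OC)cc1)C(C)=C | intermediate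
13 | B-alkyl-9-borabicyclo[3.3.1]nonane from 12, boron on the terminal carbon of the former isopropenyl group (epimers at CH(CH3), not isolated) | C/C(=C\CO[Si](c1ccccc1)(c1ccccc1)C(C)(C)C)CC[C@@H]([C@@](C)(O)COCc1ccc(OC)cc1)C(C)CB1C2CCCC1CCC2 | intermediate
14 | (2R,3R,6E)-8-[(tert-butyldiphenylsilyl)oxy]-3-(1-hydroxypropan-2-yl)-1-[(4-methoxybenzyl)oxy]-2,6-dimethyloct-6-en-2-ol (both epimers at CH(CH3)) | C/C(=C\CO[Si](c1ccccc1)(c1ccccc1)C(C)(C)C)CC[C@@H]([C@@](C)(O)COCc1ccc(OC)cc1)C(C)CO | intermediate
15 | (4R,5R)-4-{(3E)-5-[(tert-butyldiphenylsilyl)oxy]-3-methylpent-3-en-1-yl}-5-{[(4-methoxybenzyl)oxy]methyl}-3,5-dimethyloxolan-2-ol (epimers at C2 and C3, not isolated) | C/C(=C\CO[Si](c1ccccc1)(c1ccccc1)C(C)(C)C)CC[C@@H]1C(C)C(O)O[C@@]1(C)COCc1ccc(OC)cc1 | intermediate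
16 | (4R,5R)-4-{(3E)-5-[(tert-butyldiphenylsilyl)oxy]-3-methylpent-3-en-1-yl}-5-{[(4-methoxybenzyl)oxy]methyl}-3,5-dimethyloxolan-2-one (both C3 epimers) | C/C(=C\CO[Si](c1ccccc1)(c1ccccc1)C(C)(C)C)CC[C@@H]1C(C)C(=O)O[C@@]1(C)COCc1ccc(OC)cc1 | intermediate
17 | acetyl chloride | CC(=O)Cl | starting material
18 | lithium enolate of 16 (not isolated) | C/C(=C\CO[Si](c1ccccc1)(c1ccccc1)C(C)(C)C)CC[C@@H]1C(C)=C([O-])O[C@@]1(C)COCc1ccc(OC)cc1.[Li+] | intermediate
19 | (3S,4R,5R)-3-acetyl-4-{(3E)-5-[(tert-butyldiphenylsilyl)oxy]-3-methylpent-3-en-1-yl}-5-{[(4-methoxybenzyl)oxy]methyl}-3,5-dimethyloxolan-2-one (acetyl cis to CH2OPMB, trans to the chain) | C/C(=C\CO[Si](c1ccccc1)(c1ccccc1)C(C)(C)C)CC[C@@H]1[C@@](C)(C(C)=O)C(=O)O[C@@]1(C)COCc1ccc(OC)cc1 | intermediate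
20 | (3S,4R,5R)-3-acetyl-4-{(3E)-5-[(tert-butyldiphenylsilyl)oxy]-3-methylpent-3-en-1-yl}-5-(hydroxymethyl)-3,5-dimethyloxolan-2-one | C/C(=C\CO[Si](c1ccccc1)(c1ccccc1)C(C)(C)C)CC[C@@H]1[C@@](C)(C(C)=O)C(=O)O[C@@]1(C)CO | intermediate
21 | (2R,3R,4S)-4-acetyl-3-{(3E)-5-[(tert-butyldiphenylsilyl)oxy]-3-methylpent-3-en-1-yl}-2,4-dimethyl-5-oxooxolane-2-carbaldehyde | C/C(=C\CO[Si](c1ccccc1)(c1ccccc1)C(C)(C)C)CC[C@@H]1[C@@](C)(C(C)=O)C(=O)O[C@@]1(C)C=O | intermediate
22 | (1S,5R,8R)-8-{(3E)-5-[(tert-butyldiphenylsilyl)oxy]-3-methylpent-3-en-1-yl}-4-hydroxy-1,5-dimethyl-6-oxabicyclo[3.2.1]octane-2,7-dione (either C4 epimer, not isolated) | C/C(=C\CO[Si](c1ccccc1)(c1ccccc1)C(C)(C)C)CC[C@@H]1[C@]2(C)C(=O)O[C@@]1(C)C(O)CC2=O | intermediate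
23 | (1S,5S,8R)-8-{(3E)-5-[(tert-butyldiphenylsilyl)oxy]-3-methylpent-3-en-1-yl}-1,5-dimethyl-6-oxabicyclo[3.2.1]oct-3-ene-2,7-dione | C/C(=C\CO[Si](c1ccccc1)(c1ccccc1)C(C)(C)C)CC[C@@H]1[C@]2(C)C(=O)O[C@@]1(C)C=CC2=O | intermediate
24 | (1S,5S,8R)-8-{(3E)-5-[(tert-butyldiphenylsilyl)oxy]-3-methylpent-3-en-1-yl}-1,5-dimethyl-6-oxabicyclo[3.2.1]octane-2,7-dione | C/C(=C\CO[Si](c1ccccc1)(c1ccccc1)C(C)(C)C)CC[C@@H]1[C@]2(C)C(=O)O[C@@]1(C)CCC2=O | intermediate
25 | (1S,2R,5S,8R)-8-{(3E)-5-[(tert-butyldiphenylsilyl)oxy]-3-methylpent-3-en-1-yl}-2-hydroxy-1,5-dimethyl-6-oxabicyclo[3.2.1]octan-7-one (equatorial hydroxyl) | C/C(=C\CO[Si](c1ccccc1)(c1ccccc1)C(C)(C)C)CC[C@@H]1[C@]2(C)C(=O)O[C@@]1(C)CC[C@H]2O | intermediate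
26 | (1S,2R,5S,8R)-8-{(3E)-5-[(tert-butyldiphenylsilyl)oxy]-3-methylpent-3-en-1-yl}-1,5-dimethyl-6-oxabicyclo[3.2.1]octane-2,7-diol (both C7 epimers) | C/C(=C\CO[Si](c1ccccc1)(c1ccccc1)C(C)(C)C)CC[C@@H]1[C@]2(C)C(O)O[C@@]1(C)CC[C@H]2O | intermediate
27 | (1R,2R,5S,8R)-8-{(3E)-5-[(tert-butyldiphenylsilyl)oxy]-3-methylpent-3-en-1-yl}-1,5-dimethyl-6-oxabicyclo[3.2.1]octan-2-ol | C/C(=C\CO[Si](c1ccccc1)(c1ccccc1)C(C)(C)C)CC[C@@H]1[C@]2(C)CO[C@@]1(C)CC[C@H]2O | intermediate
28 | (1R,2R,5S,8R)-8-[(3E)-5-hydroxy-3-methylpent-3-en-1-yl]-1,5-dimethyl-6-oxabicyclo[3.2.1]octan-2-ol | C/C(=C\CO)CC[C@@H]1[C@]2(C)CO[C@@]1(C)CC[C@H]2O | intermediate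
29 | 7-hydroxycoumarin (7-hydroxy-2H-chromen-2-one) | O=c1ccc2ccc(O)cc2o1 | starting material
30 | 7-{[(2E)-5-[(1R,2R,5S,8R)-2-hydroxy-1,5-dimethyl-6-oxabicyclo[3.2.1]octan-8-yl]-3-methylpent-2-en-1-yl]oxy}-2H-chromen-2-one | C/C(=C\COc1ccc2ccc(=O)oc2c1)CC[C@@H]1[C@]2(C)CO[C@@]1(C)CC[C@H]2O | target

## Step count and least certain steps

Total: 20 steps. Longest linear sequence: 20 steps (1 → 30); compounds 6, 11, 17 and 29 are purchased.

Step 14 (key step). The most likely failure is that the β-keto lactone is cleaved or rearranged before dehydration: the aldolate oxygen on C4 is five atoms from the lactone carbonyl C7 and can take over the acyl group, and any adventitious nucleophile can cleave at C2 by a retro-Claisen path. The reaction may also stall at the aldol stage if E1cB elimination is slow. The fallback separates the C–C bond formation from the elimination and avoids a free alkoxide. Setting out from 21, soft enolisation (Me3SiOTf, Et3N, CH2Cl2, 0 °C) gives the trimethylsilyl enol ether F1, again at the only enolisable site. BF3·OEt2 at −78 °C promotes an intramolecular Mukaiyama aldol addition to the β-hydroxy ketone 22, which is now isolated. It is converted into the mesylate F2 (MsCl, Et3N, 0 °C) and eliminated with DBU at 0 °C, returning to the route at 23.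

Step 8. The substitution has to take place at a secondary carbon next to a fully substituted one. If it is slow, magnesium-halide-promoted rearrangement of the epoxide to a carbonyl compound, bromohydrin formation, or base-induced elimination to an allylic alcohol may take over. The fallback uses the smallest carbon nucleophile and no Lewis acid. Setting out from 10, LiC≡CH·H2NCH2CH2NH2 in DMSO opens the epoxide at the same carbon with inversion to the ethynyl carbinol F3. Anti-Markovnikov hydroboration of the terminal alkyne with dicyclohexylborane and oxidation (NaBO3·4H2O) gives the aldehyde, which closes to the lactol F4. TEMPO/PhI(OAc)2 oxidises it to the lactone F5, and methylation of its enolate (LiN(i-Pr)2, CH3I, −78 °C) returns to the route at 16, as its 3,4-trans epimer.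

Step 11. Two processes may interfere: O-acylation of the tetrasubstituted enolate, and acylation on the wrong face, since the CH2OPMB group on C5 lies on the face that has to be attacked even though the adjacent chain shields the other one. The fallback replaces the acid chloride by a small aldehyde, which can only react at carbon. Setting out from 16, the lithium enolate is treated with acetaldehyde at −78 °C to give the β-hydroxy lactone F6 (carbinol configuration irrelevant), and Dess–Martin oxidation returns to the route at 19.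

Step 16. The risk is poor facial selectivity: the lactone carbonyl that covers the unwanted face is flat, so hydride delivery from that side could compete and give the axial alcohol. The fallback replaces kinetic hydride delivery by electron-transfer reduction under thermodynamic control (SmI2, THF/i-PrOH, 0 °C), in which protonation of the intermediate carbanion should lead to the more stable equatorial alcohol. It sets out from 24 and returns at 25; no new compound arises (F0).

Step 18. The Lewis acid may ionise the allylic silyl ether, leading to loss of the protecting group or reduction or cyclisation of the allyl cation; over-reduction of the lactol to the diol in step 17 is a lesser risk. The fallback forms the ether by displacement instead of ionic hydrogenation. Setting out from 25, LiAlH4 (THF, 0 °C) reduces the lactone to the triol F7. The primary hydroxyl is sulfonylated selectively (TsCl, pyridine, 0 °C) to the primary tosylate F8, and NaH in THF closes the oxolane by a 5-exo-tet attack of the cis tertiary alkoxide, returning to the route at 27.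

## Further compounds

F1 | step 14 | (2R,3R,4S)-3-{(3E)-5-[(tert-butyldiphenylsilyl)oxy]-3-methylpent-3-en-1-yl}-2,4-dimethyl-5-oxo-4-{1-[(trimethylsilyl)oxy]ethenyl}oxolane-2-carbaldehyde | C/C(=C\CO[Si](c1ccccc1)(c1ccccc1)C(C)(C)C)CC[C@@H]1[C@@](C)(C(=C)O[Si](C)(C)C)C(=O)O[C@@]1(C)C=O
F2 | step 14 | (1S,5R,8R)-8-{(3E)-5-[(tert-butyldiphenylsilyl)oxy]-3-methylpent-3-en-1-yl}-1,5-dimethyl-2,7-dioxo-6-oxabicyclo[3.2.1]octan-4-yl methanesulfonate (either C4 epimer) | C/C(=C\CO[Si](c1ccccc1)(c1ccccc1)C(C)(C)C)CC[C@@H]1[C@]2(C)C(=O)O[C@@]1(C)C(OS(C)(=O)=O)CC2=O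
F3 | step 8 | (2R,3R,6E)-8-[(tert-butyldiphenylsilyl)oxy]-3-ethynyl-1-[(4-methoxybenzyl)oxy]-2,6-dimethyloct-6-en-2-ol | C/C(=C\CO[Si](c1ccccc1)(c1ccccc1)C(C)(C)C)CC[C@@H]([C@@](C)(O)COCc1ccc(OC)cc1)C#C
F4 | step 8 | (4R,5R)-4-{(3E)-5-[(tert-butyldiphenylsilyl)oxy]-3-methylpent-3-en-1-yl}-5-{[(4-methoxybenzyl)oxy]methyl}-5-methyloxolan-2-ol (both C2 epimers) | C/C(=C\CO[Si](c1ccccc1)(c1ccccc1)C(C)(C)C)CC[C@@H]1CC(O)O[C@@]1(C)COCc1ccc(OC)cc1
F5 | step 8 | (4R,5R)-4-{(3E)-5-[(tert-butyldiphenylsilyl)oxy]-3-methylpent-3-en-1-yl}-5-{[(4-methoxybenzyl)oxy]methyl}-5-methyloxolan-2-one | C/C(=C\CO[Si](c1ccccc1)(c1ccccc1)C(C)(C)C)CC[C@@H]1CC(=O)O[C@@]1(C)COCc1ccc(OC)cc1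
F6 | step 11 | (3S,4R,5R)-4-{(3E)-5-[(tert-butyldiphenylsilyl)oxy]-3-methylpent-3-en-1-yl}-3-(1-hydroxyethyl)-5-{[(4-methoxybenzyl)oxy]methyl}-3,5-dimethyloxolan-2-one (either carbinol epimer) | C/C(=C\CO[Si](c1ccccc1)(c1ccccc1)C(C)(C)C)CC[C@@H]1[C@@](C)(C(C)O)C(=O)O[C@@]1(C)COCc1ccc(OC)cc1
F0 | step 16 | none | none
F7 | step 18 | (1S,2R,3R,4R)-2-{(3E)-5-[(tert-butyldiphenylsilyl)oxy]-3-methylpent-3-en-1-yl}-3-(hydroxymethyl)-1,3-dimethylcyclohexane-1,4-diol | C/C(=C\CO[Si](c1ccccc1)(c1ccccc1)C(C)(C)C)CC[C@@H]1[C@](C)(CO)[C@H](O)CC[C@]1(C)O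
F8 | step 18 | primary 4-methylbenzenesulfonate of F7 (ester of the CH2OH group on the quaternary ring carbon) | C/C(=C\CO[Si](c1ccccc1)(c1ccccc1)C(C)(C)C)CC[C@@H]1[C@](C)(COS(=O)(=O)c2ccc(C)cc2)[C@H](O)CC[C@]1(C)O
A1 | alternative 1 | 3-[(1R,2R,5S,8R)-2-[(tert-butyldimethylsilyl)oxy]-1,5-dimethyl-6-oxabicyclo[3.2.1]octan-8-yl]propanenitrile | N#CCC[C@@H]1[C@]2(C)CO[C@@]1(C)CC[C@H]2O[Si](C)(C)C(C)(C)C
A2 | alternative 1 | 3-[(1R,3R,6S)-3-[(tert-butyldimethylsilyl)oxy]-6-hydroxy-2,2,6-trimethylcyclohexyl]propanenitrile | N#CCC[C@@H]1C(C)(C)[C@H](O[Si](C)(C)C(C)(C)C)CC[C@]1(C)O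
A3 | alternative 2 | (1S,5S,8R)-1,5-dimethyl-8-[(phenylsulfonyl)methyl]-6-oxabicyclo[3.2.1]octane-2,7-dione | O=S(=O)(C[C@@H]1[C@]2(C)C(=O)O[C@@]1(C)CCC2=O)c1ccccc1
A4 | alternative 2 | methyl (6S,7E)-2,6-dimethyl-3-oxo-8-(phenylsulfonyl)-6-[(triethylsilyl)oxy]oct-7-enoate (either C2 epimer) | COC(=O)C(C)C(=O)CC[C@](C)(O[Si](CC)(CC)CC)/C=C/S(=O)(=O)c1ccccc1
A5 | alternative 2 | (S)-linalool, (3S)-3,7-dimethylocta-1,6-dien-3-ol | CC(C)=CCC[C@](C)(O)C=C
A6 | alternative 3 | 2-[(1R,5S,8R)-1,5-dimethyl-2-oxo-6-oxabicyclo[3.2.1]octan-8-yl]ethyl 2,2-dimethylpropanoate | CC(C)(C)C(=O)OCC[C@@H]1[C@]2(C)CO[C@@]1(C)CCC2=O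
A7 | alternative 3 | 2-[(3R,4R)-2,4-dimethyl-4-(prop-2-enoyl)oxolan-3-yl]ethyl 2,2-dimethylpropanoate (either C2 epimer) | C=CC(=O)[C@@]1(C)COC(C)[C@@H]1CCOC(=O)C(C)(C)C
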